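**Strategy.** Ring B (C5–C6–C7–C8–C9–C10) is cut at its two opposite bonds, C5–C10 and C7–C8, so that both rings of the decalin unravel to one acyclic chain. A temporary C6 ketone makes C5 and C7 nucleophilic and an α-methyl enal makes C10 and C8 electrophilic: base triggers a 6-exo Michael addition (ring A, quaternary C5, trans C10–H) followed by aldol condensation (ring B), giving the bicyclic C6 enone in one operation. The precursor is an open-chain keto ester enal whose single controlling stereocentre, C4, comes from an auxiliary-controlled Diels–Alder adduct unzipped by ozonolysis; the enone then guides installation of the C9 arylmethyl and C8 methyl groups.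

Key step: step 8

Remark on numbering: ring A = C1, C2, C3 (isopropylidene), C4 (2-carboxyethyl chain), C5 (angular CH3), C10 (angular H); ring B = C5, C6, C7, C8 (CH3), C9 (CH3 and CH2Ar), C10; C11 = benzylic CH2. "α" is the face of the C5 methyl, "β" the opposite face.
Remark on the chemistry: 3-methylpenta-1,3-diene is sold as an E/Z mixture and only the E isomer is expected to cycloadd; the C9–H stereocentre formed in step 8 is erased in step 9, so its configuration is immaterial (the equatorial-methyl epimer is drawn).

**Step 1**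
Reactants: 1 (R)-4-benzyl-1,3-oxazolidin-2-one; 2 acryloyl chloride
Product: 3 (R)-3-acryloyl-4-benzyl-1,3-oxazolidin-2-one
Conditions: MeMgBr (1.0 equiv), THF, 0 °C; then 2, −78 → 0 °C
Reagents that add atoms: none
Why: N-acylation of the bromomagnesium salt of the oxazolidinone should give the chiral dienophile without polymerisation of the acryloyl unit (imide formation).

**Step 2**
Reactants: 3 (R)-3-acryloyl-4-benzyl-1,3-oxazolidin-2-one; 4 (E)-3-methylpenta-1,3-diene
Product: 5 cis Diels–Alder adduct, (R)-4-benzyl-3-[(1S,2S)-2,3-dimethylcyclohex-3-ene-1-carbonyl]-1,3-oxazolidin-2-one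
Conditions: Et2AlCl (1.4 equiv), CH2Cl2, −78 °C, excess diene
Reagents that add atoms: none
Why: The aluminium-chelated s-cis acrylimide should undergo an endo Diels–Alder reaction on the face opposite the benzyl group, with the terminal methyl of the diene directing the acyl group to the adjacent ("ortho") carbon, so that the future C4 is set as S and the C5 methyl is cis to it.

**Step 3**
Reactants: 5 cis Diels–Alder adduct
Product: 6 (1S,2S)-N-methoxy-N,2,3-trimethylcyclohex-3-ene-1-carboxamide
Conditions: MeNHOMe·HCl, AlMe3, CH2Cl2, 0 °C → rt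
Reagents that add atoms: N,O-dimethylhydroxylamine hydrochloride, CNOC.Cl
Why: Aluminium amide transamination should cleave the exocyclic imide carbonyl to the Weinreb amide and release the auxiliary without touching the α-stereocentre.

**Step 4**
Reactants: 6 Weinreb amide; 7 but-3-en-1-ylmagnesium bromide
Product: 8 1-[(1S,2S)-2,3-dimethylcyclohex-3-en-1-yl]pent-4-en-1-one
Conditions: THF, 0 °C; aq. NH4Cl
Reagents that add atoms: none
Why: Grignard addition to a Weinreb amide stops at the chelated tetrahedral intermediate, so the ketone (future C3, with C2, C1 and C10 attached) should form on work-up without over-addition or epimerisation of C4.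

**Step 5**
Reactants: 8 ketone
Product: 9 2-(but-3-en-1-yl)-2-[(1S,2S)-2,3-dimethylcyclohex-3-en-1-yl]-1,3-dioxolane
Conditions: TMSOCH2CH2OTMS, TMSOTf (cat.), CH2Cl2, −78 → −20 °C; pyridine quench
Reagents that add atoms: 1,2-bis(trimethylsilyloxy)ethane, C[Si](C)(C)OCCO[Si](C)(C)C
Why: Aprotic silyl-triflate-catalysed ketalisation should mask the C3 ketone at low temperature, which avoids acid-mediated epimerisation of C4 and later blocks enolisation toward C4.

**Step 6**
Reactants: 9 ketal; 10 methacrolein
Product: 11 (E)-5-{2-[(1S,2S)-2,3-dimethylcyclohex-3-en-1-yl]-1,3-dioxolan-2-yl}-2-methylpent-2-enal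
Conditions: second-generation Hoveyda–Grubbs catalyst RuCl2(H2IMes)(=CH-C6H4-2-O-i-Pr) (5 mol %), CH2Cl2, 40 °C, excess 10
Reagents that add atoms: none
Why: Olefin cross-metathesis of the terminal alkene with methacrolein should give the (E)-trisubstituted enal (C10=C9–C8), while the unstrained trisubstituted ring alkene stays out of the reaction.

**Step 7**
Reactants: 11 enal
Product: 13 keto ester enal, via methoxy hydroperoxide 12 (not isolated)
Conditions: O3 (1 equiv, dye end-point), NaHCO3, CH2Cl2/MeOH, −78 °C; then Ac2O, Et3N, 0 °C → rt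
Reagents that add atoms: ozone, [O-][O+]=O; methanol, CO
Why: Ozone should cleave the electron-rich trisubstituted ring alkene in preference to the electron-poor enal, and dehydration of the methanol-trapped carbonyl oxide (unsymmetrical ozonolysis) should deliver the C6 methyl ketone and the methyl ester of the C4 chain directly.

**Step 8**
Reactants: 13 keto ester enal
Product: 16 trans-fused bicyclic C6 enone, via Michael adduct 14 (not isolated), via aldol adduct 15 (not isolated)
Conditions: KOt-Bu (0.5 equiv), t-BuOH/THF, 0.01 M, 0 → 40 °C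
Reagents that add atoms: none
Why: Reversible deprotonation gives the more substituted C5 enolate of the methyl ketone, which adds to C10 of the enal (6-exo-trig, ring A); the keto aldehyde then equilibrates to the C7 enolate, which attacks the C8 aldehyde (6-enolexo-exo-trig aldol, ring B), and E1cB loss of water makes the sequence irreversible. The closest known reaction type is the Robinson-type Michael/aldol-condensation [3+3] annulation of ketones or β-keto esters with enals, here run intramolecularly so that both rings close in one operation. C5 is controlled by allylic 1,3-strain in the tetrasubstituted enolate: C4–H eclipses the enolate double bond and the tether through C3 forces C10 to attack syn to C3, so the 2-(methoxycarbonyl)ethyl chain ends equatorial and cis to the axial C5 methyl. C10 is controlled by a chair transition state with the enal equatorial and synclinal to the enolate (potassium chelation), which should place C10–H trans to the C5 methyl. The step needs C–C formation from C5 and not from C7, C4 or the ester α-carbon: only the C5 enolate reaches C10 through a six-membered ring (C7 would need an eight-membered one), the dioxolane removes the competing 5-exo donor at C4 and protects C4 from epimerisation, and the only aldol that closes a six-membered ring is C7 onto C8.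

**Step 9**
Reactants: 16 bicyclic enone
Product: 17 tert-butyldimethylsilyl dienol ether (C6–OSi, C6=C7, C8=C9)
Conditions: KN(SiMe3)2, THF, −78 °C; TBSCl, −78 → 0 °C
Reagents that add atoms: tert-butyldimethylsilyl chloride, CC(C)(C)[Si](C)(C)Cl
Why: Because C5 is quaternary the enone has no α′-hydrogen, so the base should remove the γ-hydrogen at C9 and O-silylation should give a single through-conjugated silyl dienol ether.

**Step 10**
Reactants: 18 4-methoxy-2-methylphenol; 19 paraformaldehyde
Product: 20 2-hydroxy-5-methoxy-3-methylbenzaldehyde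
Conditions: MgCl2, Et3N, MeCN, reflux; aq. HCl
Reagents that add atoms: none
Why: Magnesium-phenoxide-directed ortho-formylation should occur at the only free ortho position.

**Step 11**
Reactants: 20 2-hydroxy-5-methoxy-3-methylbenzaldehyde
Product: 21 2-(benzyloxy)-5-methoxy-3-methylbenzaldehyde
Conditions: BnBr, K2CO3, DMF, rt
Reagents that add atoms: benzyl bromide, BrCc1ccccc1
Why: Williamson etherification of the phenoxide protects the phenol as a donor group that survives Lewis acid, cuprate, low-valent titanium and hot base.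

**Step 12**
Reactants: 21 2-(benzyloxy)-5-methoxy-3-methylbenzaldehyde
Product: 22 [2-(benzyloxy)-5-methoxy-3-methylphenyl]methanol
Conditions: NaBH4, MeOH, 0 °C
Reagents that add atoms: none
Why: Borohydride reduction of the aldehyde should give the benzylic alcohol cleanly.

**Step 13**
Reactants: 22 benzylic alcohol
Product: 23 2-(benzyloxy)-1-(bromomethyl)-5-methoxy-3-methylbenzene
Conditions: PBr3, Et2O, 0 °C
Reagents that add atoms: phosphorus tribromide, BrP(Br)Br
Why: Substitution of the activated benzylic alcohol with PBr3 should give the ionisable benzylic bromide.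

**Step 14**
Reactants: 17 silyl dienol ether; 23 benzylic bromide
Product: 24 C9-arylmethyl enone
Conditions: ZnBr2 (0.3 equiv), CH2Cl2, −40 → 0 °C
Reagents that add atoms: none
Why: ZnBr2 should ionise the alkoxy-stabilised benzylic bromide and the silyl dienol ether should attack through its γ-carbon C9 (vinylogous Mukaiyama-type SN1 alkylation) on the β face, away from the axial C5 methyl, which creates the C9 quaternary centre with CH2Ar trans to that methyl and returns the C6 enone.

**Step 15**
Reactants: 24 C9-arylmethyl enone; 25 methyllithium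
Product: 27 C8-methyl enol acetate, via lithium enolate 26 (not isolated)
Conditions: MeLi, CuI, Et2O, −40 → 0 °C (Me2CuLi); then Ac2O, 0 °C → rt
Reagents that add atoms: acetic anhydride, CC(=O)OC(C)=O
Why: Gilman cuprate 1,4-addition should deliver the methyl group axially to C8, antiparallel to the axial C9 methyl and therefore cis to CH2Ar, and O-acetylation of the enolate masks the C6 carbonyl for the next two steps.

**Step 16**
Reactants: 27 enol acetate
Product: 28 C3 ketone
Conditions: pyridinium p-toluenesulfonate (cat.), acetone/H2O, 50 °C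
Reagents that add atoms: water, O
Why: Mild acid-catalysed ketal hydrolysis should free the C3 ketone while the enol acetate, ester and benzyl ether survive and C4 is not epimerised.

**Step 17**
Reactants: 28 C3 ketone; 29 acetone
Product: 30 C3-isopropylidene enol acetate
Conditions: TiCl4, Zn, pyridine, THF, reflux; slow addition of 28 and excess acetone
Reagents that add atoms: none
Why: Mixed McMurry coupling with excess acetone should convert the only free ketone into the tetrasubstituted isopropylidene without a basic ylide that could epimerise C4, the strongly exergonic deoxygenation paying for the allylic strain against the C4 chain.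

**Step 18**
Reactants: 30 isopropylidene enol acetate
Product: 33 benzyl-protected seco acid, via keto acid 31 (not isolated), via hydrazone 32 (not isolated)
Conditions: KOH, diethylene glycol, 120 °C; then N2H4·H2O, 140 → 200 °C; aq. HCl
Reagents that add atoms: potassium hydroxide, [K+].[OH-]
Why: Hydroxide should cleave the enol acetate and the methyl ester, and Wolff–Kishner reduction of the liberated C6 ketone removes the temporary oxygen that activated C5 and C7 in the key step.

**Step 19**
Reactants: 33 benzyl-protected seco acid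
Product: 34 target CNP0299684.1
Conditions: H2 (1 atm), Pd/C, EtOAc, rt, stopped at consumption of 33
Reagents that add atoms: none
Why: Hydrogenolysis of the aryl benzyl ether should be much faster than hydrogenation of the hindered tetrasubstituted alkene.

**Compound list**
1 | (R)-4-benzyl-1,3-oxazolidin-2-one | O=C1OC[C@@H](Cc2ccccc2)N1 | starting material
2 | acryloyl chloride | C=CC(=O)Cl | starting material
3 | (R)-3-acryloyl-4-benzyl-1,3-oxazolidin-2-one | C=CC(=O)N1[C@H](Cc2ccccc2)COC1=O | intermediate
4 | (E)-3-methylpenta-1,3-diene | C=C/C(C)=C/C | starting material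
5 | (R)-4-benzyl-3-[(1S,2S)-2,3-dimethylcyclohex-3-ene-1-carbonyl]-1,3-oxazolidin-2-one (cis adduct) | C[C@@H]1C(C)=CCC[C@@H]1C(=O)N1[C@H](Cc2ccccc2)COC1=O | intermediate
6 | (1S,2S)-N-methoxy-N,2,3-trimethylcyclohex-3-ene-1-carboxamide | C[C@@H]1C(C)=CCC[C@@H]1C(=O)N(C)OC | intermediate
7 | but-3-en-1-ylmagnesium bromide | C=CCC[Mg]Br | starting material
8 | 1-[(1S,2S)-2,3-dimethylcyclohex-3-en-1-yl]pent-4-en-1-one | C[C@@H]1C(C)=CCC[C@@H]1C(=O)CCC=C | intermediate
9 | 2-(but-3-en-1-yl)-2-[(1S,2S)-2,3-dimethylcyclohex-3-en-1-yl]-1,3-dioxolane | C[C@@H]1C(C)=CCC[C@@H]1C1(CCC=C)OCCO1 | intermediate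
10 | methacrolein (2-methylprop-2-enal) | C=C(C)C=O | starting material
11 | (E)-5-{2-[(1S,2S)-2,3-dimethylcyclohex-3-en-1-yl]-1,3-dioxolan-2-yl}-2-methylpent-2-enal | C[C@@H]1C(C)=CCC[C@@H]1C1(CC/C=C(\C)C=O)OCCO1 | intermediate
12 | methoxy hydroperoxide from ring cleavage of 11 (not isolated; peroxy-acetal carbon undefined) | CC(=O)[C@@H](C)[C@H](CCC(OC)OO)C1(CC/C=C(\C)C=O)OCCO1 | intermediate
13 | methyl (4S,5S)-5-methyl-4-{2-[(E)-4-methyl-5-oxopent-3-en-1-yl]-1,3-dioxolan-2-yl}-6-oxoheptanoate | CC(=O)[C@@H](C)[C@H](CCC(=O)OC)C1(CC/C=C(\C)C=O)OCCO1 | intermediate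
14 | Michael adduct (not isolated): ring A closed; C5 bears CH3 and acetyl, C10 bears the 1-oxopropan-2-yl group trans to the acetyl group; C3 dioxolane; C4 chain cis to C5–CH3 | O=C[C@H](C)[C@H]1CCC2(OCCO2)[C@@H](CCC(=O)OC)[C@]1(C)C(C)=O | intermediate
15 | aldol adduct (not isolated): trans-decalin with C6 ketone and C8 hydroxyl (carbinol configuration undefined) | C[C@@H]1[C@H]2CCC3(OCCO3)[C@@H](CCC(=O)OC)[C@]2(C)C(=O)CC1O | intermediate
16 | trans-fused bicyclic enone: methyl 3-(decalin-4-yl)propanoate with C3 ethylene ketal, C4 chain α (cis to C5–CH3), C10–H β, C6 ketone, C7=C8, C9–CH3 | C[C@@H]1[C@H]2CCC3(OCCO3)[C@@H](CCC(=O)OC)[C@]2(C)C(=O)C=C1 | intermediate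
17 | tert-butyldimethylsilyl dienol ether of 16 (C6–OSi, C6=C7, C8=C9) | CC=1[C@H]2CCC3(OCCO3)[C@@H](CCC(=O)OC)[C@]2(C)C(O[Si](C)(C)C(C)(C)C)=CC=1 | intermediate
18 | 4-methoxy-2-methylphenol | COc1ccc(O)c(C)c1 | starting material
19 | paraformaldehyde (as formaldehyde) | C=O | starting material
20 | 2-hydroxy-5-methoxy-3-methylbenzaldehyde | COc1cc(C)c(O)c(C=O)c1 | intermediate
21 | 2-(benzyloxy)-5-methoxy-3-methylbenzaldehyde | COc1cc(C)c(OCc2ccccc2)c(C=O)c1 | intermediate
22 | [2-(benzyloxy)-5-methoxy-3-methylphenyl]methanol | COc1cc(C)c(OCc2ccccc2)c(CO)c1 | intermediate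
23 | 2-(benzyloxy)-1-(bromomethyl)-5-methoxy-3-methylbenzene | COc1cc(C)c(OCc2ccccc2)c(CBr)c1 | intermediate
24 | C9-arylmethyl enone: as 16, with C9 quaternary (CH3 α, CH2Ar β; Ar = 2-benzyloxy-5-methoxy-3-methylphenyl) | COc1cc(C)c(OCc2ccccc2)c(C[C@]2(C)[C@H]3CCC4(OCCO4)[C@@H](CCC(=O)OC)[C@]3(C)C(=O)C=C2)c1 | intermediate
25 | methyllithium | [Li]C | starting material
26 | lithium C6 enolate after methyl addition at C8 (not isolated) | COc1cc(C)c(OCc2ccccc2)c(C[C@]2(C)[C@H]3CCC4(OCCO4)[C@@H](CCC(=O)OC)[C@]3(C)C([O-])=C[C@@H]2C)c1.[Li+] | intermediate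
27 | enol acetate: C6–OAc, C6=C7, C8–CH3 β (cis to CH2Ar), C3 ketal | COc1cc(C)c(OCc2ccccc2)c(C[C@]2(C)[C@H]3CCC4(OCCO4)[C@@H](CCC(=O)OC)[C@]3(C)C(OC(C)=O)=C[C@@H]2C)c1 | intermediate
28 | C3 ketone (ketal removed from 27) | COc1cc(C)c(OCc2ccccc2)c(C[C@]2(C)[C@H]3CCC(=O)[C@@H](CCC(=O)OC)[C@]3(C)C(OC(C)=O)=C[C@@H]2C)c1 | intermediate
29 | acetone | CC(C)=O | starting material
30 | C3-isopropylidene enol acetate | COc1cc(C)c(OCc2ccccc2)c(C[C@]2(C)[C@H]3CCC(=C(C)C)[C@@H](CCC(=O)OC)[C@]3(C)C(OC(C)=O)=C[C@@H]2C)c1 | intermediate
31 | C6 keto acid (not isolated) | COc1cc(C)c(OCc2ccccc2)c(C[C@]2(C)[C@H]3CCC(=C(C)C)[C@@H](CCC(=O)O)[C@]3(C)C(=O)C[C@@H]2C)c1 | intermediate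
32 | C6 hydrazone (not isolated) | COc1cc(C)c(OCc2ccccc2)c(C[C@]2(C)[C@H]3CCC(=C(C)C)[C@@H](CCC(=O)O)[C@]3(C)C(=NN)C[C@@H]2C)c1 | intermediate
33 | benzyl-protected seco acid (O-benzyl ether of the target) | COc1cc(C)c(OCc2ccccc2)c(C[C@]2(C)[C@H]3CCC(=C(C)C)[C@@H](CCC(=O)O)[C@]3(C)CC[C@@H]2C)c1 | intermediate
34 | CNP0299684.1 | COc1cc(C)c(O)c(C[C@]2(C)[C@H]3CCC(=C(C)C)[C@@H](CCC(=O)O)[C@]3(C)CC[C@@H]2C)c1 | target

**Step count and risks**
Total steps: 19. Longest linear sequence: 15 steps (steps 1–9 and 14–19); the aryl fragment (steps 10–13) joins at step 14.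

Steps most likely to fail:

1. Step 8 (key step). The Michael addition may lose trans ring-fusion control, and the enal may oligomerise or deconjugate under base before it cyclises. Fallback, changing the acceptor and the second ring closure: from ketal 9, cross-metathesis with methyl methacrylate should give the (E)-enoate F1 and ozonolysis as in step 7 the keto diester F2. KOt-Bu in THF should then effect a Michael/Claisen double cyclisation to the cyclohexane-1,3-dione F3, in which no aldehyde is exposed to base and the reversible Michael step is drained by formation of the stable dione enolate. O-Triflation at the less hindered C8 oxygen (Tf2O, 2,6-lutidine) should give the β-triflyloxy enone F4, and palladium-catalysed formate reduction (Pd(OAc)2, PPh3, HCO2H, Bu3N) would return to the route at enone 16.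

2. Step 14. Attack may occur through C7 instead of C9, the electron-rich benzylic bromide may self-condense by Friedel–Crafts alkylation, or facial bias at the congested C9 may be insufficient. Fallback, changing the electrophile to a carbonyl: from dienol ether 17 and aldehyde 21, a vinylogous Mukaiyama aldol reaction (BF3·OEt2, CH2Cl2, −78 °C) should give the γ-aldol adduct F5 at C9. Phenyl chlorothionoformate with DMAP should then give the thionocarbonate F6, and Barton–McCombie deoxygenation (Bu3SnH, AIBN, toluene, 80 °C) would return to the route at enone 24.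

3. Step 17. C4 may epimerise through a titanium enolate, the coupling may stop at the pinacol stage, or the α-branched ketone may fail to cross-couple. Fallback, building the alkene by cross-coupling instead of carbonyl coupling: from ketone 28, kinetic deprotonation on the unhindered C2 side (KN(SiMe3)2, PhNTf2, THF, −78 °C) should give the vinyl triflate F7 without touching C4. Suzuki–Miyaura coupling with isopropenylboronic acid pinacol ester (Pd(PPh3)4, K3PO4) should give the diene F8, and 1,4-hydrogenation with H2 and (naphthalene)Cr(CO)3 should place hydrogen at C2 and at the terminal CH2, returning to the route at 30.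

**Further compounds**
F1 | step 8 | methyl (E)-5-{2-[(1S,2S)-2,3-dimethylcyclohex-3-en-1-yl]-1,3-dioxolan-2-yl}-2-methylpent-2-enoate | C[C@@H]1C(C)=CCC[C@@H]1C1(CC/C=C(\C)C(=O)OC)OCCO1
F2 | step 8 | keto diester: methyl ester analogue of 13 (enoate in place of enal) | CC(=O)[C@@H](C)[C@H](CCC(=O)OC)C1(CC/C=C(\C)C(=O)OC)OCCO1
F3 | step 8 | trans-fused bicyclic 6,8-dione (cyclohexane-1,3-dione in ring B) | C[C@@H]1[C@H]2CCC3(OCCO3)[C@@H](CCC(=O)OC)[C@]2(C)C(=O)CC1=O
F4 | step 8 | β-triflyloxy enone (C8–OTf, C7=C8, C6 ketone) | C[C@@H]1[C@H]2CCC3(OCCO3)[C@@H](CCC(=O)OC)[C@]2(C)C(=O)C=C1OS(=O)(=O)C(F)(F)F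
F5 | step 14 | γ-aldol adduct: C9–CH(OH)Ar enone (carbinol configuration undefined) | COc1cc(C)c(OCc2ccccc2)c(C(O)[C@]2(C)[C@H]3CCC4(OCCO4)[C@@H](CCC(=O)OC)[C@]3(C)C(=O)C=C2)c1
F6 | step 14 | O-phenyl thionocarbonate of F5 | COc1cc(C)c(OCc2ccccc2)c(C(OC(=S)Oc2ccccc2)[C@]2(C)[C@H]3CCC4(OCCO4)[C@@H](CCC(=O)OC)[C@]3(C)C(=O)C=C2)c1
F7 | step 17 | vinyl triflate (C3–OTf, C2=C3) of 28 | COc1cc(C)c(OCc2ccccc2)c(C[C@]2(C)[C@H]3CC=C(OS(=O)(=O)C(F)(F)F)[C@@H](CCC(=O)OC)[C@]3(C)C(OC(C)=O)=C[C@@H]2C)c1
F8 | step 17 | 3-isopropenyl diene (C2=C3–C(CH3)=CH2) | COc1cc(C)c(OCc2ccccc2)c(C[C@]2(C)[C@H]3CC=C(C(C)=C)[C@@H](CCC(=O)OC)[C@]3(C)C(OC(C)=O)=C[C@@H]2C)c1
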